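**Strategy**

Everything rests on disconnecting the C1–C8 bond of ring B. Ring A (C1–C2–C3–C4–C5–C9) hides a mirror plane through C5 and C2, so the cyclisation precursor is a 1,5-dimethoxycyclohexa-1,4-diene whose non-stereogenic future C5 carries prenyl and a (2R,3R)-2,3-epoxygeranyl chain. A silyl triflate then makes one of the two diastereotopic enol ether carbons (C1) open the epoxide at tertiary C8 with inversion: one operation closes ring B, fixes C1, C5 and quaternary C8 (methyl axial, homoprenyl equatorial) and leaves an exo oxygen on C7, which is later exchanged for prenyl. C2 oxidation, bridgehead prenylation, C3 aroylation and deprotection complete the target.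

Key step: step 5

Remark on numbering: C1–C9 are the core atoms of the target (C1, C5 bridgeheads; C2–C3–C4 in ring A; C6–C7–C8 in ring B with C8 bonded to C1; C9 the one-carbon bridge); exo at C7 means equatorial on chair ring B, away from ring A; prenyl = 3-methylbut-2-en-1-yl, homoprenyl = 4-methylpent-3-en-1-yl.

Assumption: the enolised trione is treated as one compound in all its tautomers (drawn as C2 ketone/C4 enol), and 1, 4, 5 and 19 are purchased (4 is otherwise one Birch reduction from 1,3-dimethoxybenzene).

**Route**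

Step 1
Reactants: 1 geraniol
Product: 2 (2R,3R)-2,3-epoxygeraniol
Conditions: Ti(OiPr)4 (cat.), D-(−)-diethyl tartrate (cat.), t-BuOOH, 4 Å sieves, CH2Cl2, −20 °C
Reagents that add atoms: tert-butyl hydroperoxide, CC(C)(C)OO
Why: Katsuki–Sharpless asymmetric epoxidation, in which the titanium tartrate binds the allylic hydroxyl so that only the 2,3-alkene is oxidised, the D-(−)-tartrate delivers oxygen to the face that gives the (2R,3R) epoxide, and the E geometry fixes methyl cis to CH2OH.

Step 2
Reactants: 2 (2R,3R)-2,3-epoxygeraniol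
Product: 3 (2S,3R)-2-(bromomethyl)-3-methyl-3-(4-methylpent-3-en-1-yl)oxirane
Conditions: CBr4, PPh3, NaHCO3 (solid buffer), CH2Cl2, 0 °C
Reagents that add atoms: tetrabromomethane, BrC(Br)(Br)Br
Why: Appel reaction, in which bromide displaces the oxyphosphonium group at the primary carbon only, so both oxirane carbons keep their arrangement (the 2-descriptor becomes S only because CH2Br outranks C3).

Step 3
Reactants: 4 1,5-dimethoxycyclohexa-1,4-diene; 5 prenyl bromide
Product: 7 1,5-dimethoxy-6-(3-methylbut-2-en-1-yl)cyclohexa-1,4-diene, via 6-lithio-1,5-dimethoxycyclohexa-1,4-diene 6 (not isolated)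
Conditions: t-BuLi, THF, −78 °C; then 5, −78 → 0 °C
Reagents that add atoms: none
Why: Metalation–alkylation of a Birch-type diene, in which t-BuLi removes the doubly allylic C6–H between the two methoxy-bearing carbons and the cyclohexadienyl anion is alkylated at its central carbon by SN2; no stereocentre is formed.

Step 4
Reactants: 7 1,5-dimethoxy-6-(3-methylbut-2-en-1-yl)cyclohexa-1,4-diene; 3 epoxygeranyl bromide
Product: 9 (2R,3R)-2-{[2,6-dimethoxy-1-(3-methylbut-2-en-1-yl)cyclohexa-2,5-dien-1-yl]methyl}-3-methyl-3-(4-methylpent-3-en-1-yl)oxirane, via 6-lithio-6-prenyl-1,5-dimethoxycyclohexa-1,4-diene 8 (not isolated)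
Conditions: t-BuLi, THF, −78 → −40 °C; then 3, −78 → −20 °C
Reagents that add atoms: none
Why: Second metalation at the same carbon and SN2 alkylation by the primary, oxirane-activated bromide (the central-carbon selectivity of Birch reductive alkylation), giving a quaternary carbon with two identical ring arms that is not stereogenic, while the oxirane carbons are untouched.

Step 5
Reactants: 9 epoxygeranyl prenyl dimethoxycyclohexadiene
Product: 11 7,9-epoxy-4,9-dimethoxy-8-methyl-8-(4-methylpent-3-en-1-yl)-5-(3-methylbut-2-en-1-yl)bicyclo[3.3.1]non-3-ene, via oxocarbenium triflate 10 (not isolated)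
Conditions: Me3SiOTf (cat.), 2,6-lutidine, CH2Cl2, −78 °C; aq NaHCO3
Reagents that add atoms: none
Why: Me3SiOTf silylates the epoxide oxygen, the enol ether carbon C1 attacks tertiary C8 anti to the departing oxygen (SN2-like, inversion), and the C9 oxocarbenium ion 10 is captured by the C7 silyloxy oxygen with release of the silyl group, so the acid turns over. The closest known reaction type is the Lewis acid-mediated epoxide-opening cation–olefin cyclisation with an enol ether as terminating nucleophile, as used for bicyclo[3.3.1]nonane cores of polyprenylated acylphloroglucinols. Ring B (C1–C8–C7–C6–C5–C9) closes by 6-endo opening of the epoxide with the enol ether C=C inside the new ring (enolendo), and the ketal ring (O–C9–C5–C6–C7) closes 5-exo-trig onto the oxocarbenium carbon. C8 is set by inversion of the (3R) oxirane carbon made in step 1 (methyl axial, homoprenyl equatorial); C1 and C5 are set by group selection between the two diastereotopic enol ethers through the chair-like transition state that keeps the C7–O bond equatorial and anti-periplanar to the forming C1–C8 bond; C9 follows from the oxygen bridge, which only an exo C7 oxygen can close. The step needs attack at C8 and not C7, which the cation-stabilising tertiary centre and six- over five-membered ring formation secure, and reaction of an enol ether and not a prenyl-type alkene, which the far higher nucleophilicity of the enol ether at −78 °C secures.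

Step 6
Reactants: 11 bridged methyl ketal
Product: 12 7,9-epoxy-4,9-dimethoxy-8-methyl-8-(4-methylpent-3-en-1-yl)-5-(3-methylbut-2-en-1-yl)bicyclo[3.3.1]non-3-en-2-one
Conditions: Pd(OH)2/C (cat.), t-BuOOH, K2CO3 (cat.), CH2Cl2, 0 °C → rt
Reagents that add atoms: tert-butyl hydroperoxide, CC(C)(C)OO
Why: Radical allylic oxidation, in which t-BuOO• abstracts the C2–H that is allylic to the electron-rich enol ether and the C2 peroxide collapses to the ketone (Kornblum–DeLaMare), giving the vinylogous ester while the ketal masks C9 and the C7 oxygen and no stereocentre is touched.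

Step 7
Reactants: 12 bridged ketal vinylogous ester
Product: 13 7-exo-hydroxy-4-methoxy-8-methyl-8-(4-methylpent-3-en-1-yl)-5-(3-methylbut-2-en-1-yl)bicyclo[3.3.1]non-3-ene-2,9-dione
Conditions: p-TsOH·H2O (cat.), acetone/H2O, rt
Reagents that add atoms: water, O
Why: Acid-catalysed ketal hydrolysis driven by release of the 7-oxabicyclo[2.2.1]heptane strain, in which the ring C9–O bond breaks, C7 keeps its C–O bond and configuration, ring B relaxes to the chair and the much less basic vinylogous ester survives.

Step 8
Reactants: 13 C7 alcohol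
Product: 14 O-phenyl thionocarbonate of 13 at the 7-exo oxygen
Conditions: PhOC(S)Cl, pyridine, DMAP (cat.), CH2Cl2, rt
Reagents that add atoms: O-phenyl chlorothionoformate, S=C(Cl)Oc1ccccc1
Why: DMAP-catalysed O-acylation (Barton–McCombie-type activation) of the accessible equatorial hydroxyl, with C7 unchanged.

Step 9
Reactants: 14 C7 thionocarbonate
Product: 15 7-exo-allyl-4-methoxy-8-methyl-8-(4-methylpent-3-en-1-yl)-5-(3-methylbut-2-en-1-yl)bicyclo[3.3.1]non-3-ene-2,9-dione
Conditions: Bu3SnCH2CH=CH2 (neat, large excess), AIBN, 80 °C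
Reagents that add atoms: allyltributylstannane, C=CC[Sn](CCCC)(CCCC)CCCC
Why: Keck radical allylation, in which stannyl radical addition to C=S and β-scission give the C7 radical, whose endo lobe is blocked by ring A so that the stannane is attacked (SH2') on the exo face and allyl takes the place of the oxygen; the equatorial homoprenyl chain on C8 lies in the nodal plane of this radical in the rigid bicycle, which together with neat stannane should disfavour 5-exo closure.

Step 10
Reactants: 15 C7 allyl compound
Product: 16 4-methoxy-8-methyl-8-(4-methylpent-3-en-1-yl)-5,7-exo-bis(3-methylbut-2-en-1-yl)bicyclo[3.3.1]non-3-ene-2,9-dione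
Conditions: 2-methyl-2-butene (excess), second-generation Grubbs catalyst, CH2Cl2, 40 °C
Reagents that add atoms: 2-methyl-2-butene, CC=C(C)C
Why: Olefin cross-metathesis, in which only the monosubstituted allyl alkene is engaged by the ruthenium carbene and is capped with the isopropylidene unit, while the trisubstituted prenyl-type alkenes and the vinylogous ester are spectators.

Step 11
Reactants: 16 C1–H diketone; 5 prenyl bromide
Product: 18 4-methoxy-8-methyl-8-(4-methylpent-3-en-1-yl)-1,5,7-exo-tris(3-methylbut-2-en-1-yl)bicyclo[3.3.1]non-3-ene-2,9-dione, via bridgehead C1-lithio diketone 17 (not isolated)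
Conditions: LiN(iPr)2, THF, −78 °C; then 5, −78 → 0 °C
Reagents that add atoms: none
Why: Bridgehead metalation–alkylation, in which the amide removes C1–H, the only proton flanked by the C2 and C9 carbonyls, and the configurationally locked bridgehead anion is alkylated by prenyl bromide on its single open face with retention.

Step 12
Reactants: 19 2,4,5-trihydroxybenzaldehyde
Product: 20 2,4,5-tris(prop-2-en-1-yloxy)benzaldehyde
Conditions: allyl bromide, K2CO3, DMF, 60 °C
Reagents that add atoms: allyl bromide, C=CCBr
Why: Williamson ether synthesis on the three phenoxides, giving ethers that tolerate organolithiums and hydroxide and can later be removed without acid.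

Step 13
Reactants: 18 triprenyl vinylogous ester; 20 2,4,5-tris(prop-2-en-1-yloxy)benzaldehyde
Product: 22 C3 {hydroxy[2,4,5-tris(prop-2-en-1-yloxy)phenyl]methyl} derivative of 18 (carbinol epimers), via C3-lithio vinylogous ester 21 (not isolated)
Conditions: lithium 2,2,6,6-tetramethylpiperidide, THF, −78 °C; then 20; aq NH4Cl
Reagents that add atoms: none
Why: Vinylic α-metalation of the β-methoxy enone at C3 by the hindered amide (no other acidic proton remains) followed by 1,2-addition to the aldehyde; the carbinol centre forms as a mixture that the next step erases.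

Step 14
Reactants: 22 C3 carbinol
Product: 23 C3 [2,4,5-tris(prop-2-en-1-yloxy)benzoyl] derivative of 18
Conditions: Dess–Martin periodinane, CH2Cl2, 0 °C → rt
Reagents that add atoms: none
Why: Dess–Martin oxidation of the allylic and benzylic secondary alcohol to the aryl ketone under neutral conditions that leave allyl ethers and prenyl groups alone.

Step 15
Reactants: 23 C3 aroyl vinylogous methyl ester
Product: 24 tri-O-allyl derivative of the target (free C2/C4 enolised trione)
Conditions: LiOH, dioxane/H2O, 90 °C, argon; then 1 M HCl to pH 3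
Reagents that add atoms: lithium hydroxide, [Li+].[OH-]
Why: Addition–elimination of hydroxide at C4 of the vinylogous ester (conjugate addition, loss of methoxide) gives the enolised trione, and because the allyl ethers are inert no free ortho-phenoxide can close onto C4.

Step 16
Reactants: 24 tri-O-allyl derivative of the target
Product: 25 target
Conditions: Pd(PPh3)4 (cat.), morpholine, THF, rt, argon; dilute acid work-up with ascorbic acid
Reagents that add atoms: none
Why: Tsuji–Trost deallylation, in which zerovalent palladium ionises the three aryl allyl ethers and morpholine captures the allyl units irreversibly (any O-allylated enol is re-ionised), under neutral conditions that spare the prenyl groups and avoid acid-induced pyran formation.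

**Compound list**

1 | geraniol, (2E)-3,7-dimethylocta-2,6-dien-1-ol | CC(C)=CCC/C(C)=C/CO | starting material
2 | (2R,3R)-2,3-epoxygeraniol, [(2R,3R)-3-methyl-3-(4-methylpent-3-en-1-yl)oxiran-2-yl]methanol | CC(C)=CCC[C@]1(C)[C@H](O1)CO | intermediate
3 | (2S,3R)-2-(bromomethyl)-3-methyl-3-(4-methylpent-3-en-1-yl)oxirane (same spatial arrangement as 2) | CC(C)=CCC[C@]1(C)[C@H](O1)CBr | intermediate
4 | 1,5-dimethoxycyclohexa-1,4-diene | COC1=CCC=C(OC)C1 | starting material
5 | prenyl bromide, 1-bromo-3-methylbut-2-ene | CC(C)=CCBr | starting material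
6 | 6-lithio-1,5-dimethoxycyclohexa-1,4-diene | [Li]C1C(OC)=CCC=C1OC | intermediate
7 | 1,5-dimethoxy-6-(3-methylbut-2-en-1-yl)cyclohexa-1,4-diene | COC1=CCC=C(OC)C1CC=C(C)C | intermediate
8 | 6-lithio-1,5-dimethoxy-6-(3-methylbut-2-en-1-yl)cyclohexa-1,4-diene | [Li]C1(CC=C(C)C)C(OC)=CCC=C1OC | intermediate
9 | (2R,3R)-2-{[2,6-dimethoxy-1-(3-methylbut-2-en-1-yl)cyclohexa-2,5-dien-1-yl]methyl}-3-methyl-3-(4-methylpent-3-en-1-yl)oxirane | CC(C)=CCC[C@]1(C)[C@H](O1)CC2(CC=C(C)C)C(OC)=CCC=C2OC | intermediate
10 | ring B-closed C9 O-methyl oxocarbenium triflate with 7-exo trimethylsilyloxy group | CC(C)=CCC[C@@]1(C)[C@H](O[Si](C)(C)C)C[C@]2(CC=C(C)C)C(=[O+]C)[C@H]1CC=C2OC.[O-]S(=O)(=O)C(F)(F)F | intermediate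
11 | 7,9-epoxy-4,9-dimethoxy-8-methyl-8-homoprenyl-5-prenylbicyclo[3.3.1]non-3-ene (oxygen bridge from exo C7 to C9; C8 methyl axial, homoprenyl equatorial; C1–H) | CC(C)=CCC[C@@]1(C)[C@H](O3)C[C@]2(CC=C(C)C)[C@@]3(OC)[C@H]1CC=C2OC | intermediate
12 | 2-oxo derivative of 11 (C2 ketone, C3=C4–OMe vinylogous ester) | CC(C)=CCC[C@@]1(C)[C@H](O3)C[C@]2(CC=C(C)C)[C@@]3(OC)[C@H]1C(=O)C=C2OC | intermediate
13 | 7-exo-hydroxy-4-methoxy-8-methyl-8-homoprenyl-5-prenylbicyclo[3.3.1]non-3-ene-2,9-dione (C8 methyl axial) | CC(C)=CCC[C@@]1(C)[C@H](O)C[C@]2(CC=C(C)C)C(=O)[C@H]1C(=O)C=C2OC | intermediate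
14 | O-phenyl thionocarbonate of 13 at the 7-exo oxygen | CC(C)=CCC[C@@]1(C)[C@H](OC(=S)Oc3ccccc3)C[C@]2(CC=C(C)C)C(=O)[C@H]1C(=O)C=C2OC | intermediate
15 | 7-exo-allyl-4-methoxy-8-methyl-8-homoprenyl-5-prenylbicyclo[3.3.1]non-3-ene-2,9-dione | CC(C)=CCC[C@@]1(C)[C@H](CC=C)C[C@]2(CC=C(C)C)C(=O)[C@H]1C(=O)C=C2OC | intermediate
16 | 4-methoxy-8-methyl-8-homoprenyl-5,7-exo-diprenylbicyclo[3.3.1]non-3-ene-2,9-dione | CC(C)=CCC[C@@]1(C)[C@H](CC=C(C)C)C[C@]2(CC=C(C)C)C(=O)[C@H]1C(=O)C=C2OC | intermediate
17 | C1 (bridgehead) lithio derivative of 16 | CC(C)=CCC[C@@]1(C)[C@H](CC=C(C)C)C[C@]2(CC=C(C)C)C(=O)[C@@]1([Li])C(=O)C=C2OC | intermediate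
18 | 4-methoxy-8-methyl-8-homoprenyl-1,5,7-exo-triprenylbicyclo[3.3.1]non-3-ene-2,9-dione | CC(C)=CCC[C@@]1(C)[C@H](CC=C(C)C)C[C@]2(CC=C(C)C)C(=O)[C@@]1(CC=C(C)C)C(=O)C=C2OC | intermediate
19 | 2,4,5-trihydroxybenzaldehyde | O=Cc1cc(O)c(O)cc1O | starting material
20 | 2,4,5-tris(prop-2-en-1-yloxy)benzaldehyde | O=Cc1cc(OCC=C)c(OCC=C)cc1OCC=C | intermediate
21 | C3 (vinylic) lithio derivative of 18 | CC(C)=CCC[C@@]1(C)[C@H](CC=C(C)C)C[C@]2(CC=C(C)C)C(=O)[C@@]1(CC=C(C)C)C(=O)C([Li])=C2OC | intermediate
22 | 3-{hydroxy[2,4,5-tris(prop-2-en-1-yloxy)phenyl]methyl} derivative of 18 (both carbinol epimers) | CC(C)=CCC[C@@]1(C)[C@H](CC=C(C)C)C[C@]2(CC=C(C)C)C(=O)[C@@]1(CC=C(C)C)C(=O)C(C(O)c3cc(OCC=C)c(OCC=C)cc3OCC=C)=C2OC | intermediate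
23 | 3-[2,4,5-tris(prop-2-en-1-yloxy)benzoyl] derivative of 18 | CC(C)=CCC[C@@]1(C)[C@H](CC=C(C)C)C[C@]2(CC=C(C)C)C(=O)[C@@]1(CC=C(C)C)C(=O)C(C(=O)c3cc(OCC=C)c(OCC=C)cc3OCC=C)=C2OC | intermediate
24 | tri-O-allyl derivative of the target (C4 enol free) | CC(C)=CCC[C@@]1(C)[C@H](CC=C(C)C)C[C@]2(CC=C(C)C)C(=O)[C@@]1(CC=C(C)C)C(=O)C(C(=O)c3cc(OCC=C)c(OCC=C)cc3OCC=C)=C2O | intermediate
25 | target (C7 prenyl exo; C8 methyl axial and cis to it, homoprenyl equatorial) | CC(C)=CCC[C@@]1(C)[C@H](CC=C(C)C)C[C@]2(CC=C(C)C)C(=O)[C@@]1(CC=C(C)C)C(=O)C(C(=O)c1cc(O)c(O)cc1O)=C2O | target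

**Step count and risks**

Total step count: 16. Longest linear sequence: 14 steps (1, 2, 4–11, 13–16).

Steps most likely to fail:

Step 9. The C7 radical may close 5-exo onto the homoprenyl alkene on C8, or pick up hydrogen, before the slow SH2' transfer from the stannane takes place. The fallback sets out from 14 and intercepts the radical with a much faster acceptor: Giese addition to vinyltriphenylphosphonium bromide [(Me3Si)3SiH, AIBN, PhH/MeCN, 80 °C; exo-face attack as before] should give the {2-[bicyclic C7-exo]ethyl}triphenylphosphonium bromide F1. Deprotonation with NaN(SiMe3)2 in THF at −78 °C and Wittig reaction with acetone then builds the prenyl group directly, so the sequence comes back to the route at 16 and bypasses 15 and the metathesis.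

Step 6. Hydrogen abstraction at the allylic positions of the prenyl and homoprenyl chains, or oxidative cleavage of the enol ether, may compete with oxidation at C2. The fallback sets out from 9 and oxidises before ring closure, at the doubly allylic ring CH2 flanked by both enol ethers, which is the weakest C–H bond in the molecule (Pd(OH)2/C with t-BuOOH, or CrO3·3,5-dimethylpyrazole). This should give the cross-conjugated 4,4-disubstituted 3,5-dimethoxycyclohexa-2,5-dien-1-one F2. Its vinylogous ester α-carbon then opens the epoxide in the same Me3SiOTf cascade (BF3·OEt2 if more activation is needed), which comes back to the route at 12.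

Step 11. Kinetic deprotonation at the vinylic C3 position may compete with removal of the congested bridgehead proton next to quaternary C8, diverting prenyl bromide to C3. The fallback sets out from 16 and blocks C3 first: metalation with lithium 2,2,6,6-tetramethylpiperidide in the presence of Me3SiCl (in situ quench, THF, −78 °C) should give the C3 trimethylsilyl derivative F3. With C3 blocked, LiN(iPr)2 and prenyl bromide give the bridgehead-prenylated silane F4, and Bu4NF in THF removes the silyl group, which comes back to the route at 18.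

Further compounds
F1 | step 9 | {2-[C7-exo-substituted 4-methoxy-8-methyl-8-homoprenyl-5-prenyl-2,9-dioxobicyclo[3.3.1]non-3-en-7-yl]ethyl}triphenylphosphonium bromide | CC(C)=CCC[C@@]1(C)[C@H](CC[P+](c3ccccc3)(c3ccccc3)c3ccccc3)C[C@]2(CC=C(C)C)C(=O)[C@H]1C(=O)C=C2OC.[Br-]
F2 | step 6 | 3,5-dimethoxy-4-{[(2R,3R)-3-methyl-3-(4-methylpent-3-en-1-yl)oxiran-2-yl]methyl}-4-(3-methylbut-2-en-1-yl)cyclohexa-2,5-dien-1-one | CC(C)=CCC[C@]1(C)[C@H](O1)CC2(CC=C(C)C)C(OC)=CC(=O)C=C2OC
F3 | step 11 | 3-(trimethylsilyl) derivative of 16 | CC(C)=CCC[C@@]1(C)[C@H](CC=C(C)C)C[C@]2(CC=C(C)C)C(=O)[C@H]1C(=O)C([Si](C)(C)C)=C2OC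
F4 | step 11 | 3-(trimethylsilyl) derivative of 18 | CC(C)=CCC[C@@]1(C)[C@H](CC=C(C)C)C[C@]2(CC=C(C)C)C(=O)[C@@]1(CC=C(C)C)C(=O)C([Si](C)(C)C)=C2OC
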